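**Plan**

1. Locants used here: ring A (cyclohexenol) C1(OH)=C2–C3H–C4H2–C5H(isopropenyl)–C6H2; ring B (nine-membered lactone) C2–C7(=O)–O8–C9(Me)(CH2CO2Me)–C10H2–C11H–C12H(OH)–C13H–C3; ring C (γ-lactone) C11–O–C14(=O)–C13–C12.
2. Enabling feature: C14 is bonded to C13, whose neighbour C3 is β to C14 and carries the doubly activated C2 of the C1/C7 β-keto ester, while O–C11 sits 1,3 to C13 across C12. C2–C3 is therefore a retro-Michael bond to an α-alkylidene lactone, and C14–C13 is the bond made when an alkoxycarbonylpalladium on O–C11 inserts a C13≡C3 alkyne (5-exo-dig).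
3. Cuts in retro order: C2–C3 (transannular Michael) and C14–C13 (cyclocarbonylation), both in the last step from the 13-membered cycloalkyne diol 19; then C13≡C3 (ring-closing alkyne metathesis); then C7–O8 (acylketene capture by the C9 tertiary alcohol), giving a carvone-derived keto ester (C1–C7) and a triol ester (C9–C13).
4. Forward ring order: 13-membered macrolactone, then ring C, then rings A and B together.
5. Stereochemistry: C5 from (R)-carvone; C11 and C12 from a Sharpless kinetic-resolution epoxidation; C9 by 1,3-induction in a SmI2 Reformatsky lactonisation; C3 from the alkylidene geometry and the tether-enforced face in the transannular Michael addition; C13 from the cis-bridging requirement of ring C.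

Key step: step 16

Remark: the target is taken as the structure of the given SMILES, with ring A as the hydrogen-bonded enol of the β-keto ester (5S, 3R, 13S, 12S, 11R, 9S in the locants above); open-chain and macrocyclic precursors are written in the keto form.

**Route**

Step 1
Reactants: 1 (R)-(−)-carvone
Product: 2 (1R,4R,6R)-1-methyl-4-(prop-1-en-2-yl)-7-oxabicyclo[4.1.0]heptan-2-one
Conditions: H2O2 (30% aq.), NaOH (cat.), MeOH, 0 °C
Reagents that add atoms: hydrogen peroxide, OO
Why: Weitz–Scheffer nucleophilic epoxidation attacks only the enone (the isopropenyl alkene is inert to hydroperoxide anion) and should occur anti to the isopropenyl group; the epoxide stereocentres are destroyed in step 2, so only C5 matters.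

Step 2
Reactants: 2 (1R,4R,6R)-carvone epoxide
Product: 4 (3S)-3-(prop-1-en-2-yl)hept-5-ynal, via epoxy tosylhydrazone 3 (not isolated)
Conditions: TsNHNH2, CH2Cl2/AcOH (1:1), −20 °C to rt
Reagents that add atoms: none
Why: Eschenmoser–Tanabe fragmentation of the α,β-epoxy ketone hydrazone should cleave the former C2–C3 bond of carvone with loss of N2 and sulfinate, giving the methyl-capped alkyne and the aldehyde while leaving the isopropenyl-bearing stereocentre (future C5) untouched.

Step 3
Reactants: 4 (3S)-3-(prop-1-en-2-yl)hept-5-ynal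
Product: 5 tert-butyl (5S)-3-oxo-5-(prop-1-en-2-yl)non-7-ynoate
Conditions: tert-butyl diazoacetate, SnCl2 (10 mol%), CH2Cl2, rt
Reagents that add atoms: tert-butyl diazoacetate, CC(C)(C)OC(=O)C=[N+]=[N-]
Why: Roskamp homologation (Lewis-acid-mediated addition of the diazo ester to the aldehyde, then 1,2-hydride shift with loss of N2) should give the β-keto ester directly under conditions that leave the alkyne and alkene alone.

Step 4
Reactants: 6 acrolein
Product: 7 (±)-hex-1-en-4-yn-3-ol
Conditions: 1-propynylmagnesium bromide, THF, −78 to 0 °C; aq. NH4Cl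
Reagents that add atoms: 1-propynylmagnesium bromide, CC#C[Mg]Br
Why: Grignard 1,2-addition of the hard alkynyl nucleophile to the enal should give the racemic alkynyl vinyl carbinol.

Step 5
Reactants: 7 (±)-hex-1-en-4-yn-3-ol
Product: 8 (1S)-1-[(2R)-oxiran-2-yl]but-2-yn-1-ol
Conditions: Ti(OiPr)4 (0.1 equiv), L-(+)-DIPT (0.15 equiv), t-BuOOH (0.45 equiv), 4 Å MS, CH2Cl2, −20 °C
Reagents that add atoms: tert-butyl hydroperoxide, CC(C)(C)OO
Why: Sharpless kinetic resolution of a secondary allylic alcohol: with L-(+)-tartrate the fast-reacting enantiomer should be epoxidised to the erythro (anti) epoxy alcohol, which sets C12 (S) and C11 (R) together and leaves the slow enantiomer behind.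

Step 6
Reactants: 8 (1S)-1-[(2R)-oxiran-2-yl]but-2-yn-1-ol
Product: 9 tert-butyldimethyl{[(1S)-1-[(2R)-oxiran-2-yl]but-2-yn-1-yl]oxy}silane
Conditions: TBSCl, imidazole, DMF, 0 °C to rt
Reagents that add atoms: tert-butyldimethylsilyl chloride, CC(C)(C)[Si](C)(C)Cl
Why: Standard silylation masks the C12 hydroxyl so that the C11 oxygen released in step 7 is the only free hydroxyl for the later Reformatsky tether.

Step 7
Reactants: 9 silyl-protected epoxy alcohol
Product: 10 (4R,5S)-5-[(tert-butyldimethylsilyl)oxy]-2-methyloct-1-en-6-yn-4-ol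
Conditions: isopropenylmagnesium bromide, CuI (10 mol%), THF, −40 to −10 °C; aq. NH4Cl
Reagents that add atoms: isopropenylmagnesium bromide, CC(=C)[Mg]Br
Why: Copper-catalysed Grignard opening of the terminal epoxide should occur at the unhindered CH2 (future C10) by SN2, so C11 keeps its configuration, and the cold magnesium alkoxide should not promote silyl migration.

Step 8
Reactants: 10 homoallylic alcohol
Product: 11 (4R,5S)-5-[(tert-butyldimethylsilyl)oxy]-4-hydroxyoct-6-yn-2-one
Conditions: O3, CH2Cl2/MeOH, −78 °C (Sudan Red 7B end point); Me2S, −78 °C to rt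
Reagents that add atoms: ozone, [O-][O+]=O
Why: Ozonolysis with an indicator dye should cleave the electron-rich 1,1-disubstituted alkene well before the internal alkyne reacts, unmasking the methyl ketone that becomes C9.

Step 9
Reactants: 11 β-hydroxy ketone
Product: 12 (4R,5S)-5-[(tert-butyldimethylsilyl)oxy]-2-oxooct-6-yn-4-yl 2-bromoacetate
Conditions: BrCH2COBr, pyridine, CH2Cl2, −40 °C
Reagents that add atoms: bromoacetyl bromide, BrCC(Br)=O
Why: Low-temperature acylation of the only free hydroxyl with the reactive acyl bromide should install the Reformatsky tether on O–C11 without β-elimination of the β-acyloxy ketone.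

Step 10
Reactants: 12 bromoacetate
Product: 13 (4S,6R)-6-[(1S)-1-[(tert-butyldimethylsilyl)oxy]but-2-yn-1-yl]-4-hydroxy-4-methyloxan-2-one
Conditions: SmI2 (2.2 equiv), THF, −78 °C
Reagents that add atoms: none
Why: SmI2-mediated intramolecular Reformatsky reaction: the samarium enolate should add to the methyl ketone through a chelated chair with the C11 side chain equatorial and the samarium-bound ketone oxygen axial, so the new C9 hydroxyl ends up trans to the side chain (C9 S).

Step 11
Reactants: 13 δ-lactone
Product: 14 methyl (3S,5R,6S)-6-[(tert-butyldimethylsilyl)oxy]-3,5-dihydroxy-3-methylnon-7-ynoate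
Conditions: K2CO3 (0.2 equiv), MeOH, 0 °C; AcOH quench; used directly
Reagents that add atoms: methanol, CO
Why: Base-catalysed methanolysis of the δ-lactone in a large excess of methanol should deliver the methyl ester and free the C11 hydroxyl; cold, brief conditions and direct use limit relactonisation.

Step 12
Reactants: 14 dihydroxy ester
Product: 15 methyl (3S,5R,6S)-6-[(tert-butyldimethylsilyl)oxy]-3-hydroxy-3-methyl-5-[(triethylsilyl)oxy]non-7-ynoate
Conditions: TESCl, imidazole, CH2Cl2, 0 °C
Reagents that add atoms: chlorotriethylsilane, CC[Si](CC)(CC)Cl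
Why: The secondary C11 hydroxyl should be silylated selectively over the hindered tertiary C9 hydroxyl, which is left free for the fragment union.

Step 13
Reactants: 5 tert-butyl β-keto ester (1.5 equiv); 15 tertiary alcohol
Product: 17 diyne β-keto ester (5S,9S,11R,12S), via acylketene 16 (not isolated)
Conditions: toluene, 110 °C, slow argon sweep (removal of t-BuOH)
Reagents that add atoms: none
Why: Thermal loss of tert-butanol from the tert-butyl β-keto ester should generate the acylketene, which is captured by the tertiary alcohol in a pseudopericyclic addition that tolerates hindered alcohols, forming the C7–O8 ester under neutral conditions.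

Step 14
Reactants: 17 diyne β-keto ester
Product: 18 13-membered cycloalkyne lactone bis-silyl ether (5S,9S,11R,12S)
Conditions: Mo(≡CC6H4OMe-4)(OSiPh3)3 (10 mol%), 5 Å MS, toluene, 80 °C, 2 mM
Reagents that add atoms: none
Why: Ring-closing alkyne metathesis of the two methyl-capped alkynes should form the C13≡C3 triple bond with but-2-yne trapped by the sieves; the catalyst leaves the isopropenyl alkene, esters and silyl ethers untouched, and a 13-membered cycloalkyne is within the accessible ring-size range.

Step 15
Reactants: 18 macrocyclic bis-silyl ether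
Product: 19 13-membered cycloalkyne diol (5S,9S,11R,12S)
Conditions: HF·pyridine, pyridine, THF, 0 °C to rt
Reagents that add atoms: none
Why: Buffered fluoride-mediated desilylation should remove both silyl ethers without touching the tertiary β-keto ester or the methyl ester.

Step 16
Reactants: 19 cycloalkyne diol
Product: 23 target CNP0302642.1, via alkoxycarbonylpalladium complex 20 (not isolated), via E-alkylidene lactone 21 (not isolated), via Z-alkylidene lactone 22 (not isolated)
Conditions: PdI2 (5 mol%), PBu3 (10 mol%), CO (7 atm), MeCN, 60 °C; vent; then PBu3 (20 mol%), Cs2CO3 (0.2 equiv), MeCN, 40 °C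
Reagents that add atoms: carbon monoxide, [C-]#[O+]
Why: The C11 hydroxyl attacks CO on divalent palladium to give alkoxycarbonylpalladium 20, which inserts the C13≡C3 alkyne in a syn 5-exo-dig sense to form the C14–C13 bond, and protonolysis of the alkenyl–palladium bond releases E-alkylidene lactone 21; after venting, PBu3 equilibrates 21 with its Z isomer 22 by reversible conjugate addition while the carbonate generates the C1/C7-stabilised enolate, whose C2 adds across the ring to C3 before C13 is protonated. The closest known reaction types are the palladium-catalysed cyclocarbonylation of homopropargylic alcohols to α-alkylidene-γ-butyrolactones and the Michael addition of β-keto esters to α-alkylidene lactones. Ring C closes 5-exo-dig, and rings A and B close together in a 6-exo-trig transannular attack that divides the 13-membered ring into a six- and a nine-membered ring. C3 is controlled by alkene geometry plus attack face: the O8–C9–C10 tether hangs from the face of ring C that carries C10 (anti to the C12 hydroxyl), so C2 can reach C3 only from that face, and from that face the Z isomer gives 3R through a chair with equatorial isopropenyl and axial lactone, whereas the E isomer would give the C3 epimer through a chair that eclipses the lactone with the C7 carbonyl on the planar enolate (Curtin–Hammett selection). C13 is controlled by ring strain, because only protonation on the face of the C12 hydroxyl keeps the C3 and C10 arms cis on ring C, a trans-bridged five-membered ring inside the nine-membered ring being prohibitively strained. The step needs C11–OH over C12–OH (five- against four-membered insertion), alkyne over isopropenyl alkene (only the alkyne is within reach of the tethered Pd–CO2R) and C–C bond formation without β-elimination (the free C12 hydroxyl is a poor leaving group and the stabilised C2 enolate is formed far more readily than any ester enolate).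

**Compound list**

1 | (R)-(−)-carvone | CC1=CC[C@H](CC1=O)C(C)=C | starting material
2 | (1R,4R,6R)-1-methyl-4-(prop-1-en-2-yl)-7-oxabicyclo[4.1.0]heptan-2-one | C[C@@]12O[C@@H]1C[C@H](CC2=O)C(C)=C | intermediate
3 | p-toluenesulfonylhydrazone of 2 | C[C@@]12O[C@@H]1C[C@H](CC2=NNS(=O)(=O)c1ccc(C)cc1)C(C)=C | intermediate
4 | (3S)-3-(prop-1-en-2-yl)hept-5-ynal | O=CC[C@H](CC#CC)C(C)=C | intermediate
5 | tert-butyl (5S)-3-oxo-5-(prop-1-en-2-yl)non-7-ynoate | CC(C)(C)OC(=O)CC(=O)C[C@H](CC#CC)C(C)=C | intermediate
6 | acrolein | C=CC=O | starting material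
7 | (±)-hex-1-en-4-yn-3-ol (racemate) | C=CC(O)C#CC | intermediate
8 | (1S)-1-[(2R)-oxiran-2-yl]but-2-yn-1-ol | CC#C[C@H](O)[C@H]1CO1 | intermediate
9 | tert-butyldimethyl{[(1S)-1-[(2R)-oxiran-2-yl]but-2-yn-1-yl]oxy}silane | CC#C[C@H](O[Si](C)(C)C(C)(C)C)[C@H]1CO1 | intermediate
10 | (4R,5S)-5-[(tert-butyldimethylsilyl)oxy]-2-methyloct-1-en-6-yn-4-ol | C=C(C)C[C@@H](O)[C@@H](O[Si](C)(C)C(C)(C)C)C#CC | intermediate
11 | (4R,5S)-5-[(tert-butyldimethylsilyl)oxy]-4-hydroxyoct-6-yn-2-one | CC(=O)C[C@@H](O)[C@@H](O[Si](C)(C)C(C)(C)C)C#CC | intermediate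
12 | (4R,5S)-5-[(tert-butyldimethylsilyl)oxy]-2-oxooct-6-yn-4-yl 2-bromoacetate | CC(=O)C[C@@H](OC(=O)CBr)[C@@H](O[Si](C)(C)C(C)(C)C)C#CC | intermediate
13 | (4S,6R)-6-[(1S)-1-[(tert-butyldimethylsilyl)oxy]but-2-yn-1-yl]-4-hydroxy-4-methyloxan-2-one | O[C@]1(C)CC(=O)O[C@H](C1)[C@@H](O[Si](C)(C)C(C)(C)C)C#CC | intermediate
14 | methyl (3S,5R,6S)-6-[(tert-butyldimethylsilyl)oxy]-3,5-dihydroxy-3-methylnon-7-ynoate | COC(=O)C[C@@](C)(O)C[C@@H](O)[C@@H](O[Si](C)(C)C(C)(C)C)C#CC | intermediate
15 | methyl (3S,5R,6S)-6-[(tert-butyldimethylsilyl)oxy]-3-hydroxy-3-methyl-5-[(triethylsilyl)oxy]non-7-ynoate | COC(=O)C[C@@](C)(O)C[C@@H](O[Si](CC)(CC)CC)[C@@H](O[Si](C)(C)C(C)(C)C)C#CC | intermediate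
16 | (5S)-5-(prop-1-en-2-yl)non-1-en-7-yne-1,3-dione (acylketene) | O=C=CC(=O)C[C@H](CC#CC)C(C)=C | intermediate
17 | ester of the C9 tertiary hydroxyl of 15 with (5S)-3-oxo-5-(prop-1-en-2-yl)non-7-ynoic acid (diyne β-keto ester) | COC(=O)C[C@@](C)(OC(=O)CC(=O)C[C@H](CC#CC)C(C)=C)C[C@@H](O[Si](CC)(CC)CC)[C@@H](O[Si](C)(C)C(C)(C)C)C#CC | intermediate
18 | 13-membered cycloalkyne lactone, C11 triethylsilyl ether, C12 tert-butyldimethylsilyl ether (5S,9S,11R,12S) | C=C(C)[C@@H]1CC(=O)CC(=O)O[C@](C)(CC(=O)OC)C[C@@H](O[Si](CC)(CC)CC)[C@@H](O[Si](C)(C)C(C)(C)C)C#CC1 | intermediate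
19 | 13-membered cycloalkyne lactone C11,C12-diol (5S,9S,11R,12S) | C=C(C)[C@@H]1CC(=O)CC(=O)O[C@](C)(CC(=O)OC)C[C@@H](O)[C@@H](O)C#CC1 | intermediate
20 | iodobis(tributylphosphine)palladium alkoxycarbonyl complex on O–C11 of 19 | C=C(C)[C@@H]1CC(=O)CC(=O)O[C@](C)(CC(=O)OC)C[C@@H](OC(=O)[Pd-2](I)([P+](CCCC)(CCCC)CCCC)[P+](CCCC)(CCCC)CCCC)[C@@H](O)C#CC1 | intermediate
21 | macrocyclic (E)-α-alkylidene-β-hydroxy-γ-butyrolactone (C4 cis to C12) | C=C(C)[C@@H]1CC(=O)CC(=O)O[C@](C)(CC(=O)OC)C[C@H]2OC(=O)/C(=C/C1)[C@@H]2O | intermediate
22 | macrocyclic (Z)-α-alkylidene-β-hydroxy-γ-butyrolactone (C4 cis to C14) | C=C(C)[C@@H]1CC(=O)CC(=O)O[C@](C)(CC(=O)OC)C[C@H]2OC(=O)/C(=C\C1)[C@@H]2O | intermediate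
23 | CNP0302642.1 (5S,3R,13S,12S,11R,9S; tricyclic enol dilactone methyl ester) | C=C(C)[C@@H]1CC(O)=C2C(=O)O[C@](C)(CC(=O)OC)C[C@H]3OC(=O)[C@H]([C@@H]3O)[C@H]2C1 | target

**Step count**

Total steps: 16. Longest linear sequence: 13 steps (steps 4 to 16); the carvone branch (steps 1 to 3) joins at step 13.

**Steps most likely to fail, with fallbacks**

Step 16. The E-to-Z equilibration of the alkylidene lactone may be too slow relative to ring closure, so that closure proceeds from the E isomer and control at C3 is lost. The free C11 hydroxyl may also lactonise onto the methyl ester before carbonylation, and the internal, ring-bound alkyne may insert sluggishly. The fallback fixes the alkene geometry by stereospecific chemistry and closes ring C at the C–O bond. Setting out from 19, hydroxyl-directed trans-hydrostannation (Bu3SnH, [Cp*RuCl]4, CH2Cl2) should place tin on C13 and hydrogen on C3 in an anti sense to give the macrocyclic (Z)-alkenylstannane F1. Iododestannylation (I2, CH2Cl2, 0 °C) should give the (Z)-alkenyl iodide F2 with retention. Carbonylative lactonisation with the C11 hydroxyl (Pd(PPh3)4, CO 1 atm, Et3N, THF, 50 °C) should then give the Z-alkylidene lactone as an isolated compound. The route is rejoined at 22, which on treatment with Cs2CO3 in MeCN should undergo the transannular Michael addition to 23 without the need for isomerisation.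

Step 14. The acidic, chelating β-keto ester may deactivate the alkylidyne catalyst, or oligomerisation may win over closure of the 13-membered cycloalkyne. The fallback moves the ring closure to the ester bond. Setting out from 4 and 15, aldehyde 4 is converted into its dimethyl acetal F3 (HC(OMe)3, PPTS, MeOH). Alkyne cross-metathesis of 15 with an excess of F3 (same molybdenum alkylidyne, 5 Å MS, toluene), in which no 1,3-dicarbonyl is present, should give the open-chain alkyne F4. Mild acetal hydrolysis (PPTS, wet acetone) should give the aldehyde F5, and Roskamp homologation (tert-butyl diazoacetate, SnCl2) the tert-butyl β-keto ester F6. Thermolysis of F6 at high dilution in refluxing toluene should close the macrolactone by intramolecular acylketene capture at the C9 hydroxyl, and the route is rejoined at 18.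

Step 13. Capture of the acylketene by the hindered, hydrogen-bonded tertiary hydroxyl may be slow, so that ketene dimerisation consumes the fragment. The fallback forms the C1–C2 bond in place of the C7–O8 bond in the union. Setting out from 15, acylation with bromoacetyl bromide and pyridine should give the tertiary bromoacetate F7. Treatment with N,N'-ditosylhydrazine and DBU should give the diazoacetate F8. Roskamp coupling of F8 with aldehyde 4 (SnCl2, CH2Cl2, rt) should give the β-keto ester directly, and the route is rejoined at 17.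

**Further compounds**

F1 | step 16 | macrocyclic (Z)-C13-tributylstannyl alkene diol (tin cis to C4) | C=C(C)[C@@H]1CC(=O)CC(=O)O[C@](C)(CC(=O)OC)C[C@@H](O)[C@@H](O)/C(=C/C1)[Sn](CCCC)(CCCC)CCCC
F2 | step 16 | macrocyclic (Z)-C13-iodo alkene diol (iodine cis to C4) | C=C(C)[C@@H]1CC(=O)CC(=O)O[C@](C)(CC(=O)OC)C[C@@H](O)[C@@H](O)/C(I)=C/C1
F3 | step 14 | (3S)-1,1-dimethoxy-3-(prop-1-en-2-yl)hept-5-yne | COC(OC)C[C@H](CC#CC)C(C)=C
F4 | step 14 | cross-metathesis alkyne from 15 and F3 (dimethyl acetal, free C9 hydroxyl) | COC(=O)C[C@@](C)(O)C[C@@H](O[Si](CC)(CC)CC)[C@@H](O[Si](C)(C)C(C)(C)C)C#CC[C@@H](CC(OC)OC)C(C)=C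
F5 | step 14 | aldehyde from hydrolysis of F4 | COC(=O)C[C@@](C)(O)C[C@@H](O[Si](CC)(CC)CC)[C@@H](O[Si](C)(C)C(C)(C)C)C#CC[C@@H](CC=O)C(C)=C
F6 | step 14 | open-chain tert-butyl β-keto ester with free C9 hydroxyl | COC(=O)C[C@@](C)(O)C[C@@H](O[Si](CC)(CC)CC)[C@@H](O[Si](C)(C)C(C)(C)C)C#CC[C@@H](CC(=O)CC(=O)OC(C)(C)C)C(C)=C
F7 | step 13 | bromoacetate of the C9 hydroxyl of 15 | COC(=O)C[C@@](C)(OC(=O)CBr)C[C@@H](O[Si](CC)(CC)CC)[C@@H](O[Si](C)(C)C(C)(C)C)C#CC
F8 | step 13 | diazoacetate of the C9 hydroxyl of 15 | COC(=O)C[C@@](C)(OC(=O)C=[N+]=[N-])C[C@@H](O[Si](CC)(CC)CC)[C@@H](O[Si](C)(C)C(C)(C)C)C#CC
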